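## Structural features

The target is a 2-oxaspiro[4.5]deca-6,9-dien-8-one. A tetrahydrofuran (C1, O2, C3, C4, C5) is joined through the single spiro carbon C5 to a cross-conjugated cyclohexadienone (C5–C10) that carries a methoxy group at C7 next to the C8 carbonyl. The five-membered ring bears a 4-hydroxy-3-methoxyphenyl group at C3, a hydroxymethyl group at C4 and, at C1, a two-carbon chain (C1', C2'). C1' is an aryl ether of 4-(3-hydroxypropyl)-2-methoxyphenol and C2' is a primary alcohol. Four of the five stereocentres are contiguous (C3, C4, C5, C1) and the fifth, C1', is bonded to C1. The C3 aryl group is trans to the C4 hydroxymethyl group and to the C1 chain, C1/C1' are threo, and C5 is stereogenic only because the C6=C7 arm carries the methoxy group; that arm lies on the side of the C4 hydroxymethyl group. Fragile features are the dienone (rearrangement in acid, conjugate addition in base, also by the C4 CH2OH at C6) and the benzylic C3–O2 ether para to a free phenol (opening through a quinone methide). The real difficulty is the quaternary spiro carbon with two nearly identical ring arms, followed by C1 and C1' next to it. The key step exploits that, with C1 at the lactone oxidation level, C5 is the α-carbon of a γ-butyrolactone and C8 stands para to it. The six-membered ring is then the Diels–Alder adduct of an exocyclic C5=C6 methylene lactone and a 2-oxygenated butadiene (C7–C10), with the adjacent C4 stereocentre choosing the face.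

## Logic of the disconnections

39 ⇒ 38. The four O–Si bonds (phenol, C4 CH2O, C2' O, propyl O) are cut last. The free phenol para to the C3 ether and the free CH2OH next to the dienone are the reactive pairings of the molecule, so they stay masked until the end. The forward step must be a fluoride cleavage buffered against base.

38 ⇒ 37 ⇒ 35 ⇒ 34. The O–CH3 bond at C7, then the C7–O bond and the C6=C7 unsaturation are removed. C7 is the only enolisable position of 34, so the site of oxygenation is fixed by the structure. The sensitive dienone becomes a plain enone, and the configuration of C5 then depends only on which arm holds C9=C10. The forward steps demand enolate hydroxylation, a mild oxidation and O-methylation over C-methylation.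

34 ⇒ 31. The O2–C3 bond is cut and C8 is masked as a ketal. C3 is benzylic to an electron-rich ring, so the ether can be closed by ionisation, with the aryl group settling trans to the C4 substituent. This turns the ring into an open chain in which C1 is an ordinary carbinol. The forward step must ionise C3 without loss of the silyl ethers and without epimerising C4.

31 ⇒ 30 ⇒ 29 ⇒ 20 + 28. The C1–C1' bond is cut. It is the only C–C bond between side chain and core, and an auxiliary-controlled aldol sets C1 and C1' together by reagent control. The gain is convergence: a core aldehyde and an aryloxyacetyl unit. The demand is that a boron enolate adds to an aldehyde on a quaternary carbon.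

28 ⇒ 25 + 26, and 25 ⇒ 23 ⇒ 21 + 22. The N-acyl bond and the aryl O–CH2 bond are cut. Both are routine and lead to purchased materials. The only demand is that the phenol is alkylated before the primary alcohol is silylated.

20 ⇒ 19 ⇒ 18 ⇒ 17. No skeletal bond is cut. The C1–O2 acyl bond of the lactone is opened by reduction, and C1 is brought back to the aldehyde level with the C3 oxygen protected. A lactol would not enter a boron aldol, so the open aldehyde is needed. The forward sequence must tell a primary silyl ether from a secondary one.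

17 ⇒ 16 ⇒ 15. The C8 ketal is removed and the C9=C10 bond is traced back to the C8=C9 enol ether. The position of the enol ether decides the position of the double bond. The forward oxidation must outrun hydrolysis of the enol ether.

15 ⇒ 13 + 14. The C6–C7 and C5–C10 bonds are cut. This removes the whole carbocycle and the quaternary centre in one operation and leaves a lactone with two stereocentres. The forward step needs attack anti to the C4 substituent and para orientation.

13 ⇒ 10. The C5=C6 bond is cut (α-methylenation). The demand is that the exocyclic double bond does not move into the ring.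

10 ⇒ 9 ⇒ 8 ⇒ 7 ⇒ 5 + 2. The C3–C4 bond (aldol) and the lactone O2–C1 bond are cut. One syn-aldol sets C3 and C4, and lactonisation of a syn adduct can only give the trans lactone. The carboxyl group at C4 must then be reduced in the presence of the lactone.

5 ⇒ 3 + 4, and 2 ⇒ 1. An N-acyl bond and an O–Si bond are cut, both trivial.

## Other disconnections considered

Alternative 1: The cut is C3–C4, so the tetrahydrofuran is closed late by a carbene. The α-diazo ester A1 has the diazo group at C4 and a vanillyl-type benzyl ether on the C1 oxygen. With a dirhodium tetracarboxylate such as Rh2(OAc)4 the carbene would insert into the benzylic C3–H bond (1,5-insertion) to give ester A2, whose ring double bond is C9=C10 in the numbering used here.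
- In its favour: the C–H bond is activated twice (α to oxygen, benzylic to an electron-rich ring) and sits at the preferred distance. C5 has no hydrogen, so a 1,2-hydride shift is excluded. C1, C1' and the aryl ether can be assembled on an open chain.
- Better than the chosen plan on one point: it avoids an aldol on a hindered aldehyde.
- Against it: A1 must already hold the quaternary C5 as one enantiomer with its two arms differentiated, which is the problem the chosen key step solves. A diazo group next to a quaternary carbon needs deacylative diazo transfer. The aryloxy oxygen (five-membered oxonium ylide) and a 1,2-vinyl shift from C5 would compete for the carbene.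
- Structure: A2 still lacks the C8 carbonyl and the C7 oxygen and carries an ester to be reduced.
- Mechanism: both plans rest on known reaction classes and are equal in that respect.
- Step economy: the alternative is expected to be longer after its key step.

Alternative 2: The cuts are O2–C3 and C1–C5 in one two-component (3+2) step. Sc(OTf)3 would open the C5–C3 bond of the spirocyclopropyl dienone A3 to a phenolate/benzylic cation pair. The oxygen of aldehyde A4 would capture C3, and the para carbon of the phenolate would close onto the oxocarbenium carbon C1 to give A5, the fully silylated target.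
- In its favour: A5 is one deprotection from the target, and ring strain drives the opening.
- Better than the chosen plan: convergence and step count, clearly.
- Against it: C1, C3 and C5 would be set at once with only C4 and the remote aldehyde centre as guides. C3 passes through a planar cation. The configuration of C5 depends on which rotamer of the methoxyphenolate about C4–C5 closes, and the two sides differ only by a distant methoxy group. The second closure must dearomatise a phenolate in competition with proton loss from C4. A4 is configurationally labile under Lewis acid, and A3 is itself a spirodienone to be made in enantiopure form.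
- Structure and mechanism: the chosen plan gives every stereocentre its own control element; the alternative gives none for C5.
- Step economy: the alternative wins only if that control could be found.

Alternative 3: This is a change of order, not a skeletal cut. The C7–O bond is made on the symmetric 7-demethoxy dienone A6, in which C5 is not stereogenic and the C4 hydroxymethyl group is free. Its alkoxide would add to C6, the only arm it can reach (five-membered, cis-fused ether). The enolate would be hydroxylated at C7 by an N-sulfonyloxaziridine to give A7. Oxidation, β-elimination of the ether and O-methylation would follow.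
- In its favour: the two arms are told apart by the reach of a tether, which is more certain than the π-facial selectivity of an intermolecular cycloaddition.
- Better than the chosen plan: security of the C5 configuration. The spiro ring could then come from any unselective method.
- Equal: the end game from A6 is as long as the one from 34.
- Against it: A6 still needs the quaternary centre, the tetrahydrofuran and the side chain, so the route is not shortened. One hydroxyl must be free while three are protected. The conjugate addition is reversible, so the enolate must be trapped before it reverts.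
- Structure and mechanism: both plans let C4 define C5, the chosen one during ring construction and the alternative afterwards.
- Step economy: the chosen plan is more economical because the same step builds the ring.

Key step: step 8

Remarks:
- Atom labels C1–C10, C1' and C2' follow the spiro numbering of the target and are kept for open-chain intermediates.
- Ar is 3-methoxy-4-(triisopropylsilyloxy)phenyl, Ar' is 4-[3-(tert-butyldiphenylsilyloxy)propyl]-2-methoxyphenyl, TBDPS is tert-butyldiphenylsilyl, TES is triethylsilyl and TIPS is triisopropylsilyl.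
- Enolates, alkoxides and cations that are only reactive forms of a numbered compound carry no number.
- 3, 4, 14, 21, 22 and 26 are taken as purchased.
- In 13 and 15 the configurations at C3, C4 and C5 are those of the target. Compared with an all-TBS design, the phenol carries TIPS (base stability) and the primary alcohols carry TBDPS (larger facial shield at C4, acid stability).

Step 1
Reactants: 1 vanillin
Product: 2 3-methoxy-4-(triisopropylsilyloxy)benzaldehyde
Conditions: TIPSCl, imidazole, DMF, rt
Reagents that add atoms: chlorotriisopropylsilane, CC(C)[Si](Cl)(C(C)C)C(C)C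
Why: Silylation of the phenol; the triisopropylsilyl ether should survive the hydroperoxide, enolate and carbonate steps that follow, and it keeps the phenol from expelling the benzylic oxygen as a quinone methide.

Step 2
Reactants: 3 (S)-4-benzyloxazolidin-2-one; 4 methyl 4-chloro-4-oxobutanoate
Product: 5 methyl 4-[(4S)-4-benzyl-2-oxooxazolidin-3-yl]-4-oxobutanoate
Conditions: n-BuLi, THF, −78 °C; then 4, −78 → 0 °C
Reagents that add atoms: none
Why: N-acylation of the lithiated oxazolidinone; the acid chloride is far more electrophilic than the methyl ester at the other end of the chain.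

Step 3
Reactants: 5 methyl 4-[(4S)-4-benzyl-2-oxooxazolidin-3-yl]-4-oxobutanoate; 2 3-methoxy-4-(triisopropylsilyloxy)benzaldehyde
Product: 7 (4S)-4-benzyl-3-[(2S,3S)-2-Ar-5-oxotetrahydrofuran-3-carbonyl]oxazolidin-2-one (trans lactone), via syn-aldol adduct 6 (not isolated)
Conditions: 5, Bu2BOTf, iPr2NEt, CH2Cl2, −78 → 0 °C; 2, −78 → 0 °C; pH 7 buffer, MeOH, H2O2; then PPTS (cat.), PhMe, 60 °C
Reagents that add atoms: none
Why: Evans syn-aldol reaction: the imide α-CH2 (not the ester side) gives the Z boron enolate, which adds through a chair transition state on the face away from the benzyl group and sets C3 and C4 as (S,S). The carbinol then closes onto the methyl ester; a syn adduct can only give the trans lactone, which is also the more stable isomer.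

Step 4
Reactants: 7 (4S)-4-benzyl-3-[(2S,3S)-2-Ar-5-oxotetrahydrofuran-3-carbonyl]oxazolidin-2-one
Product: 8 (2S,3S)-2-Ar-5-oxotetrahydrofuran-3-carboxylic acid
Conditions: LiOH, H2O2, THF/H2O (3:1), 0 °C; Na2SO3; then 1 M HCl to pH 2
Reagents that add atoms: hydrogen peroxide, OO
Why: Hydroperoxide attacks the exocyclic imide carbonyl selectively and the peracid is reduced by sulfite; any lactone that opens should reclose on acidification. C4 is α to the carboxyl group but is already in the favoured trans arrangement.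

Step 5
Reactants: 8 (2S,3S)-2-Ar-5-oxotetrahydrofuran-3-carboxylic acid
Product: 9 (4R,5S)-5-Ar-4-(hydroxymethyl)dihydrofuran-2(3H)-one
Conditions: BH3·SMe2, THF, 0 °C → rt; MeOH quench
Reagents that add atoms: none
Why: Borane reduces a free carboxylic acid through its acyloxyborane much faster than a lactone, and the non-basic medium avoids translactonisation of the new primary alcohol.

Step 6
Reactants: 9 (4R,5S)-5-Ar-4-(hydroxymethyl)dihydrofuran-2(3H)-one
Product: 10 (4R,5S)-5-Ar-4-(TBDPS-oxymethyl)dihydrofuran-2(3H)-one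
Conditions: TBDPSCl, imidazole, DMF, rt
Reagents that add atoms: tert-butyl(chloro)diphenylsilane, CC(C)(C)[Si](Cl)(c1ccccc1)c1ccccc1
Why: Silylation of the primary alcohol; the large silyl group later shields one face of the lactone and does not migrate readily.

Step 7
Reactants: 10 (4R,5S)-5-Ar-4-(TBDPS-oxymethyl)dihydrofuran-2(3H)-one
Product: 13 (4R,5S)-5-Ar-4-(TBDPS-oxymethyl)-3-methylenedihydrofuran-2(3H)-one, via Mannich base 11 (not isolated), via ammonium iodide 12 (not isolated)
Conditions: LiN(iPr)2, THF, −78 °C; CH2=NMe2+ I−, −78 °C → rt; then MeI (excess), rt; then NaHCO3 (aq), CH2Cl2, rt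
Reagents that add atoms: dimethyl(methylene)ammonium iodide, C=[N+](C)C.[I-]
Why: Mannich reaction of the lactone enolate with the iminium salt, exhaustive N-methylation and E1cB loss of trimethylamine give the exocyclic alkene. The transient centre at C5 is removed again, and bicarbonate is mild enough to keep the double bond out of the ring.

Step 8
Reactants: 13 (4R,5S)-5-Ar-4-(TBDPS-oxymethyl)-3-methylenedihydrofuran-2(3H)-one; 14 2-(trimethylsilyloxy)buta-1,3-diene
Product: 15 (3S,4R,5S)-3-Ar-4-(TBDPS-oxymethyl)-8-(trimethylsilyloxy)-2-oxaspiro[4.5]dec-8-en-1-one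
Conditions: 14 (5 equiv), BHT (cat.), PhMe, sealed tube, 130 °C; concentrate and use crude
Reagents that add atoms: none
Why: Normal-electron-demand Diels–Alder reaction, concerted but asynchronous: the diene terminus next to the silyloxy-bearing carbon has the largest HOMO coefficient and bonds first to the β-carbon C6 of the unsaturated lactone, so C6–C7 leads, C5–C10 follows and the oxygenated carbon C8 ends para to C5. The closest known reaction type is the thermal spiroannulation of α-methylene-γ-butyrolactones with 2-silyloxybuta-1,3-dienes to 2-oxaspiro[4.5]decenones. The six-membered ring is closed by suprafacial (4+2) cycloaddition across the exocyclic C5=C6 bond, which makes C5 the spiro atom. The only new stereocentre, C5, is controlled by C4: the diene adds to the alkene face opposite the CH2OTBDPS group, so C10 ends anti and C6 syn to it, the (5S) arrangement of the target. The step needs π-facial selectivity and para regiochemistry; the first comes from the substituent directly next to C5 on a rigid five-membered ring, reinforced by the large silyl group (the C3 aryl group on the other face is one atom further away), and the second from the donor at C2 of the diene. The enol ether double bond of 15 lies at C8–C9, on the C10 arm, and so records which arm is which for step 9. BHT suppresses radical polymerisation, and the labile enol ether is not chromatographed.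

Step 9
Reactants: 15 (3S,4R,5S)-3-Ar-4-(TBDPS-oxymethyl)-8-(trimethylsilyloxy)-2-oxaspiro[4.5]dec-8-en-1-one
Product: 16 (3S,4R,5S)-3-Ar-4-(TBDPS-oxymethyl)-2-oxaspiro[4.5]dec-9-ene-1,8-dione
Conditions: Pd(OAc)2 (1.1 equiv), MeCN, rt
Reagents that add atoms: none
Why: Saegusa oxidation: the silyl enol ether gives the C9 enolate of divalent palladium, and syn β-hydride elimination takes a hydrogen from C10 and releases zerovalent palladium. The double bond can therefore appear only at C9–C10; C7 is never enolised.

Step 10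
Reactants: 16 (3S,4R,5S)-3-Ar-4-(TBDPS-oxymethyl)-2-oxaspiro[4.5]dec-9-ene-1,8-dione
Product: 17 (3S,4R,5S)-3-Ar-4-(TBDPS-oxymethyl)-8,8-(ethylenedioxy)-2-oxaspiro[4.5]dec-9-en-1-one
Conditions: (TMSOCH2)2, TMSOTf (cat.), CH2Cl2, −78 → −20 °C
Reagents that add atoms: 1,2-bis(trimethylsilyloxy)ethane, C[Si](C)(C)OCCO[Si](C)(C)C
Why: Aprotic ketalisation under silyl triflate catalysis converts enones into dioxolanes at low temperature without conjugate addition. The ketal protects C8 from the hydride steps and removes the Michael acceptor while free alkoxides are present.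

Step 11
Reactants: 17 (3S,4R,5S)-3-Ar-4-(TBDPS-oxymethyl)-8,8-(ethylenedioxy)-2-oxaspiro[4.5]dec-9-en-1-one
Product: 18 ring-opened diol with C1 as CH2OH and C3 as CH(OH)Ar (C3 S; C4 R; C5 S; C8 dioxolane)
Conditions: LiBH4, MeOH (2 equiv), THF, 0 → 40 °C
Reagents that add atoms: none
Why: Borohydride reduction of the lactone to the 1,4-diol; ketal, alkene and silyl ethers are inert.

Step 12
Reactants: 18 ring-opened diol
Product: 19 bis(triethylsilyl) ether of 18 (C1 CH2OTES; C3 CH(OTES)Ar)
Conditions: TESCl, imidazole, DMAP (cat.), DMF, rt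
Reagents that add atoms: chlorotriethylsilane, CC[Si](Cl)(CC)CC
Why: Silylation of both hydroxyls; the small triethylsilyl group reaches the hindered benzylic oxygen and is later the first silyl group to leave.

Step 13
Reactants: 19 bis(triethylsilyl) ether
Product: 20 C1 aldehyde with C3 CH(OTES)Ar (C3 S; C4 R; C5 S; C8 dioxolane)
Conditions: (COCl)2, DMSO, CH2Cl2, −78 → −40 °C; then Et3N, −78 → 0 °C
Reagents that add atoms: none
Why: Swern oxidation applied directly to a silyl ether: chlorodimethylsulfonium chloride removes the silyl group from the primary oxygen, and the alkoxysulfonium salt collapses to the aldehyde. The secondary benzylic silyl ether is too hindered to react at this temperature, and the aldehyde has no α-hydrogen.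

Step 14
Reactants: 21 4-(3-hydroxypropyl)-2-methoxyphenol; 22 bromoacetic acid
Product: 23 2-[4-(3-hydroxypropyl)-2-methoxyphenoxy]acetic acid
Conditions: NaOH (aq), 90 °C; then HCl to pH 2
Reagents that add atoms: none
Why: Williamson ether synthesis: in water only the phenoxide is formed, and it displaces bromide from the bromoacetate.

Step 15
Reactants: 23 2-[4-(3-hydroxypropyl)-2-methoxyphenoxy]acetic acid
Product: 25 2-(Ar'-oxy)acetic acid, via silyl ester 24 (not isolated)
Conditions: TBDPSCl (2.5 equiv), imidazole, DMF, rt; then K2CO3, MeOH/H2O, rt; 1 M HCl to pH 3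
Reagents that add atoms: tert-butyl(chloro)diphenylsilane, CC(C)(C)[Si](Cl)(c1ccccc1)c1ccccc1
Why: Both hydroxyl and carboxyl groups are silylated; the silyl ester is hydrolysed by mild carbonate while the primary silyl ether stays.

Step 16
Reactants: 25 2-(Ar'-oxy)acetic acid; 26 (R)-4-benzyloxazolidin-2-one
Product: 28 (R)-4-benzyl-3-[2-(Ar'-oxy)acetyl]oxazolidin-2-one, via mixed pivalic anhydride 27 (not isolated)
Conditions: PivCl, Et3N, THF, −20 °C; then 26, LiCl, −20 °C → rt
Reagents that add atoms: none
Why: N-acylation through the mixed anhydride; the oxazolidinone attacks the unhindered aryloxyacetyl carbonyl and not the pivaloyl one.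

Step 17
Reactants: 20 C1 aldehyde; 28 (R)-4-benzyl-3-[2-(Ar'-oxy)acetyl]oxazolidin-2-one
Product: 29 syn-aldol adduct: (4R)-4-benzyl-3-[(2R,3S)-2-(Ar'-oxy)-3-hydroxy-3-(C5 core)propanoyl]oxazolidin-2-one
Conditions: 28 (1.5 equiv), Bu2BOTf, Et3N, CH2Cl2, −78 → 0 °C; 20, −78 → 0 °C; pH 7 buffer, MeOH, H2O2, 0 °C
Reagents that add atoms: none
Why: Evans syn-aldol reaction of an aryloxyacetyl imide: the Z boron enolate reacts through a chair transition state, and the (R)-auxiliary fixes both the enolate face (C1') and the aldehyde face (C1), giving the threo pair with (1S). Reagent control should prevail because the α-carbon of the aldehyde carries three carbon groups of similar size and no heteroatom.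

Step 18
Reactants: 29 syn-aldol adduct
Product: 30 (1S,1'S)-diol with C1 OH and C2' OH (C3 OTES; C8 dioxolane)
Conditions: LiBH4, MeOH (1 equiv), THF, 0 °C
Reagents that add atoms: none
Why: Reductive cleavage of the exocyclic imide carbonyl gives the primary alcohol and releases the auxiliary; the ketal keeps C8 out of reach.

Step 19
Reactants: 30 (1S,1'S)-diol
Product: 31 C2' TBDPS ether of 30
Conditions: TBDPSCl, imidazole, CH2Cl2, 0 °C → rt
Reagents that add atoms: tert-butyl(chloro)diphenylsilane, CC(C)(C)[Si](Cl)(c1ccccc1)c1ccccc1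
Why: Selective silylation of the primary hydroxyl; the C1 hydroxyl is secondary and flanked by a quaternary carbon.

Step 20
Reactants: 31 C2' TBDPS ether
Product: 34 (1S,3S,4R,5S)-3-Ar-1-[(1S)-1-(Ar'-oxy)-2-(TBDPS-oxy)ethyl]-4-(TBDPS-oxymethyl)-2-oxaspiro[4.5]dec-9-en-8-one, via benzylic alcohol 32 (not isolated), via tetrahydrofuran ketal 33 (not isolated)
Conditions: CSA (0.2 equiv), CH2Cl2 (H2O-saturated), 0 °C → rt; then acetone/H2O (10:1), rt
Reagents that add atoms: water, O
Why: Acid-catalysed cycloetherification through a benzylic cation: the C3 silyl ether is cleaved, C3–O ionises with the help of the para-silyloxy and meta-methoxy groups, and the C1 hydroxyl closes the five-membered ring. The aryl group should settle trans to the C4 substituent, since attack occurs on the face away from it and the closure is reversible. Aqueous acetone then hydrolyses the allylic dioxolane after the ring is closed; the TBDPS and aryl TIPS ethers tolerate these conditions.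

Step 21
Reactants: 34 spirocyclic enone
Product: 35 7-hydroxy derivative of 34 (C7 epimers)
Conditions: KN(SiMe3)2, THF, −78 °C; 2-(phenylsulfonyl)-3-phenyloxaziridine, −78 °C; sat. NH4Cl
Reagents that add atoms: 2-(phenylsulfonyl)-3-phenyloxaziridine, O=S(=O)(c1ccccc1)N1OC1c1ccccc1
Why: Kinetic deprotonation of the 4,4-disubstituted cyclohexenone can occur only at C7 (C5 has no hydrogen) and gives the cross-conjugated dienolate, which is hydroxylated by the oxaziridine. The C7 configuration is irrelevant.

Step 22
Reactants: 35 7-hydroxy enone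
Product: 37 7-hydroxy-2-oxaspiro[4.5]deca-6,9-dien-8-one (diosphenol), via 7,8-dione 36 (not isolated)
Conditions: Dess–Martin periodinane, NaHCO3, CH2Cl2, 0 °C → rt
Reagents that add atoms: none
Why: Oxidation of the α-hydroxy ketone to the 1,2-dione, which can enolise only toward C6 and does so to give the conjugated hydroxy dienone. The electron-rich arenes and silyl ethers are untouched.

Step 23
Reactants: 37 diosphenol
Product: 38 fully silylated target (7-methoxy dienone)
Conditions: Me2SO4, K2CO3, acetone, rt
Reagents that add atoms: dimethyl sulfate, COS(=O)(=O)OC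
Why: O-alkylation of the acidic enol with a hard methylating agent; the aryl TIPS ether should withstand carbonate in acetone, so the phenol is not methylated.

Step 24
Reactants: 38 fully silylated target
Product: 39 (1S,3S,4R,5S)-3-(4-hydroxy-3-methoxyphenyl)-4-(hydroxymethyl)-1-[(1S)-2-hydroxy-1-[4-(3-hydroxypropyl)-2-methoxyphenoxy]ethyl]-7-methoxy-2-oxaspiro[4.5]deca-6,9-dien-8-one
Conditions: TBAF, AcOH (1:1), THF, 0 °C → rt
Reagents that add atoms: none
Why: Fluoride cleaves the aryl and the three primary silyl ethers. Acetic acid keeps phenoxide and alkoxide concentrations low, so neither quinone methide opening of the C3 ether nor alkoxide addition to the dienone should intervene.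

Compound list

1 | vanillin | COc1cc(C=O)ccc1O | starting material
2 | 3-methoxy-4-(triisopropylsilyloxy)benzaldehyde | COc1cc(C=O)ccc1O[Si](C(C)C)(C(C)C)C(C)C | intermediate
3 | (S)-4-benzyloxazolidin-2-one | O=C1N[C@@H](Cc2ccccc2)CO1 | starting material
4 | methyl 4-chloro-4-oxobutanoate | COC(=O)CCC(=O)Cl | starting material
5 | methyl 4-[(4S)-4-benzyl-2-oxooxazolidin-3-yl]-4-oxobutanoate | COC(=O)CCC(=O)N1[C@@H](Cc2ccccc2)COC1=O | intermediate
6 | methyl (3S)-4-[(4S)-4-benzyl-2-oxooxazolidin-3-yl]-3-[(S)-hydroxy(Ar)methyl]-4-oxobutanoate (syn-aldol adduct) | COC(=O)C[C@H](C(=O)N1[C@@H](Cc2ccccc2)COC1=O)[C@H](O)c1ccc(O[Si](C(C)C)(C(C)C)C(C)C)c(OC)c1 | intermediate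
7 | (4S)-4-benzyl-3-[(2S,3S)-2-Ar-5-oxotetrahydrofuran-3-carbonyl]oxazolidin-2-one | O=C1C[C@H](C(=O)N2[C@@H](Cc3ccccc3)COC2=O)[C@@H](c2ccc(O[Si](C(C)C)(C(C)C)C(C)C)c(OC)c2)O1 | intermediate
8 | (2S,3S)-2-Ar-5-oxotetrahydrofuran-3-carboxylic acid | O=C1C[C@H](C(=O)O)[C@@H](c2ccc(O[Si](C(C)C)(C(C)C)C(C)C)c(OC)c2)O1 | intermediate
9 | (4R,5S)-5-Ar-4-(hydroxymethyl)dihydrofuran-2(3H)-one | O=C1C[C@H](CO)[C@@H](c2ccc(O[Si](C(C)C)(C(C)C)C(C)C)c(OC)c2)O1 | intermediate
10 | (4R,5S)-5-Ar-4-(TBDPS-oxymethyl)dihydrofuran-2(3H)-one | O=C1C[C@H](CO[Si](c2ccccc2)(c2ccccc2)C(C)(C)C)[C@@H](c2ccc(O[Si](C(C)C)(C(C)C)C(C)C)c(OC)c2)O1 | intermediate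
11 | (3R,4R,5S)-5-Ar-3-(dimethylaminomethyl)-4-(TBDPS-oxymethyl)dihydrofuran-2(3H)-one (Mannich base, 3,4-trans expected) | O=C1[C@@H](CN(C)C)[C@H](CO[Si](c2ccccc2)(c2ccccc2)C(C)(C)C)[C@@H](c2ccc(O[Si](C(C)C)(C(C)C)C(C)C)c(OC)c2)O1 | intermediate
12 | trimethylammonium iodide of 11 | O=C1[C@@H](C[N+](C)(C)C)[C@H](CO[Si](c2ccccc2)(c2ccccc2)C(C)(C)C)[C@@H](c2ccc(O[Si](C(C)C)(C(C)C)C(C)C)c(OC)c2)O1.[I-] | intermediate
13 | (4R,5S)-5-Ar-4-(TBDPS-oxymethyl)-3-methylenedihydrofuran-2(3H)-one | C=C1[C@H](CO[Si](c2ccccc2)(c2ccccc2)C(C)(C)C)[C@@H](c2ccc(O[Si](C(C)C)(C(C)C)C(C)C)c(OC)c2)OC1=O | intermediate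
14 | 2-(trimethylsilyloxy)buta-1,3-diene | C=CC(=C)O[Si](C)(C)C | starting material
15 | (3S,4R,5S)-3-Ar-4-(TBDPS-oxymethyl)-8-(trimethylsilyloxy)-2-oxaspiro[4.5]dec-8-en-1-one | C1C[C@]2(CC=C1O[Si](C)(C)C)[C@H](CO[Si](c1ccccc1)(c1ccccc1)C(C)(C)C)[C@@H](c1ccc(O[Si](C(C)C)(C(C)C)C(C)C)c(OC)c1)OC2=O | intermediate
16 | (3S,4R,5S)-3-Ar-4-(TBDPS-oxymethyl)-2-oxaspiro[4.5]dec-9-ene-1,8-dione | O=C1CC[C@]2(C=C1)[C@H](CO[Si](c1ccccc1)(c1ccccc1)C(C)(C)C)[C@@H](c1ccc(O[Si](C(C)C)(C(C)C)C(C)C)c(OC)c1)OC2=O | intermediate
17 | (3S,4R,5S)-3-Ar-4-(TBDPS-oxymethyl)-8,8-(ethylenedioxy)-2-oxaspiro[4.5]dec-9-en-1-one | C1COC2(O1)CC[C@]3(C=C2)[C@H](CO[Si](c2ccccc2)(c2ccccc2)C(C)(C)C)[C@@H](c2ccc(O[Si](C(C)C)(C(C)C)C(C)C)c(OC)c2)OC3=O | intermediate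
18 | ring-opened diol: C5 of the 8,8-(ethylenedioxy)cyclohex-9-ene ring bears C1H2OH and C4H(CH2OTBDPS)–C3H(OH)Ar (C3 S, C4 R, C5 S) | OC[C@@]1(C=CC2(CC1)OCCO2)[C@H](CO[Si](c1ccccc1)(c1ccccc1)C(C)(C)C)[C@H](O)c1ccc(O[Si](C(C)C)(C(C)C)C(C)C)c(OC)c1 | intermediate
19 | bis(triethylsilyl) ether of 18 | CC[Si](CC)(CC)OC[C@@]1(C=CC2(CC1)OCCO2)[C@H](CO[Si](c1ccccc1)(c1ccccc1)C(C)(C)C)[C@H](O[Si](CC)(CC)CC)c1ccc(O[Si](C(C)C)(C(C)C)C(C)C)c(OC)c1 | intermediate
20 | C1 aldehyde with C3 CH(OTES)Ar (C3 S, C4 R, C5 S) | O=C[C@@]1(C=CC2(CC1)OCCO2)[C@H](CO[Si](c1ccccc1)(c1ccccc1)C(C)(C)C)[C@H](O[Si](CC)(CC)CC)c1ccc(O[Si](C(C)C)(C(C)C)C(C)C)c(OC)c1 | intermediate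
21 | 4-(3-hydroxypropyl)-2-methoxyphenol | COc1cc(CCCO)ccc1O | starting material
22 | bromoacetic acid | OC(=O)CBr | starting material
23 | 2-[4-(3-hydroxypropyl)-2-methoxyphenoxy]acetic acid | COc1cc(CCCO)ccc1OCC(=O)O | intermediate
24 | tert-butyldiphenylsilyl 2-(Ar'-oxy)acetate | COc1cc(CCCO[Si](c2ccccc2)(c2ccccc2)C(C)(C)C)ccc1OCC(=O)O[Si](c1ccccc1)(c1ccccc1)C(C)(C)C | intermediate
25 | 2-(Ar'-oxy)acetic acid | COc1cc(CCCO[Si](c2ccccc2)(c2ccccc2)C(C)(C)C)ccc1OCC(=O)O | intermediate
26 | (R)-4-benzyloxazolidin-2-one | O=C1N[C@H](Cc2ccccc2)CO1 | starting material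
27 | 2-(Ar'-oxy)acetic pivalic anhydride | COc1cc(CCCO[Si](c2ccccc2)(c2ccccc2)C(C)(C)C)ccc1OCC(=O)OC(=O)C(C)(C)C | intermediate
28 | (R)-4-benzyl-3-[2-(Ar'-oxy)acetyl]oxazolidin-2-one | COc1cc(CCCO[Si](c2ccccc2)(c2ccccc2)C(C)(C)C)ccc1OCC(=O)N1[C@H](Cc2ccccc2)COC1=O | intermediate
29 | syn-aldol adduct (C1 S, acyl C1' R by priority change, C3 S, C4 R, C5 S) | O=C1OC[C@@H](Cc2ccccc2)N1C(=O)[C@H](Oc1ccc(CCCO[Si](c2ccccc2)(c2ccccc2)C(C)(C)C)cc1OC)[C@@H](O)[C@@]1(C=CC2(CC1)OCCO2)[C@H](CO[Si](c1ccccc1)(c1ccccc1)C(C)(C)C)[C@H](O[Si](CC)(CC)CC)c1ccc(O[Si](C(C)C)(C(C)C)C(C)C)c(OC)c1 | intermediate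
30 | (1S,1'S)-diol with C1 OH and C2' OH | OC[C@H](Oc1ccc(CCCO[Si](c2ccccc2)(c2ccccc2)C(C)(C)C)cc1OC)[C@@H](O)[C@@]1(C=CC2(CC1)OCCO2)[C@H](CO[Si](c1ccccc1)(c1ccccc1)C(C)(C)C)[C@H](O[Si](CC)(CC)CC)c1ccc(O[Si](C(C)C)(C(C)C)C(C)C)c(OC)c1 | intermediate
31 | C2' TBDPS ether of 30 | CC(C)(C)[Si](c1ccccc1)(c1ccccc1)OC[C@H](Oc1ccc(CCCO[Si](c2ccccc2)(c2ccccc2)C(C)(C)C)cc1OC)[C@@H](O)[C@@]1(C=CC2(CC1)OCCO2)[C@H](CO[Si](c1ccccc1)(c1ccccc1)C(C)(C)C)[C@H](O[Si](CC)(CC)CC)c1ccc(O[Si](C(C)C)(C(C)C)C(C)C)c(OC)c1 | intermediate
32 | C3 benzylic alcohol from 31 | CC(C)(C)[Si](c1ccccc1)(c1ccccc1)OC[C@H](Oc1ccc(CCCO[Si](c2ccccc2)(c2ccccc2)C(C)(C)C)cc1OC)[C@@H](O)[C@@]1(C=CC2(CC1)OCCO2)[C@H](CO[Si](c1ccccc1)(c1ccccc1)C(C)(C)C)[C@H](O)c1ccc(O[Si](C(C)C)(C(C)C)C(C)C)c(OC)c1 | intermediate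
33 | C8 ethylene ketal of 34 | C1COC2(O1)CC[C@]3(C=C2)[C@H](CO[Si](c2ccccc2)(c2ccccc2)C(C)(C)C)[C@@H](c2ccc(O[Si](C(C)C)(C(C)C)C(C)C)c(OC)c2)O[C@@H]3[C@H](CO[Si](c2ccccc2)(c2ccccc2)C(C)(C)C)Oc2ccc(CCCO[Si](c3ccccc3)(c3ccccc3)C(C)(C)C)cc2OC | intermediate
34 | (1S,3S,4R,5S)-3-Ar-1-[(1S)-1-(Ar'-oxy)-2-(TBDPS-oxy)ethyl]-4-(TBDPS-oxymethyl)-2-oxaspiro[4.5]dec-9-en-8-one | O=C1CC[C@]2(C=C1)[C@H](CO[Si](c1ccccc1)(c1ccccc1)C(C)(C)C)[C@@H](c1ccc(O[Si](C(C)C)(C(C)C)C(C)C)c(OC)c1)O[C@@H]2[C@H](CO[Si](c1ccccc1)(c1ccccc1)C(C)(C)C)Oc1ccc(CCCO[Si](c2ccccc2)(c2ccccc2)C(C)(C)C)cc1OC | intermediate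
35 | 7-hydroxy derivative of 34 (C7 epimers) | O=C1C(O)C[C@]2(C=C1)[C@H](CO[Si](c1ccccc1)(c1ccccc1)C(C)(C)C)[C@@H](c1ccc(O[Si](C(C)C)(C(C)C)C(C)C)c(OC)c1)O[C@@H]2[C@H](CO[Si](c1ccccc1)(c1ccccc1)C(C)(C)C)Oc1ccc(CCCO[Si](c2ccccc2)(c2ccccc2)C(C)(C)C)cc1OC | intermediate
36 | 7,8-dione from 35 | O=C1C(=O)C[C@]2(C=C1)[C@H](CO[Si](c1ccccc1)(c1ccccc1)C(C)(C)C)[C@@H](c1ccc(O[Si](C(C)C)(C(C)C)C(C)C)c(OC)c1)O[C@@H]2[C@H](CO[Si](c1ccccc1)(c1ccccc1)C(C)(C)C)Oc1ccc(CCCO[Si](c2ccccc2)(c2ccccc2)C(C)(C)C)cc1OC | intermediate
37 | 7-hydroxy-2-oxaspiro[4.5]deca-6,9-dien-8-one (diosphenol), otherwise as 34 | OC1=C[C@]2(C=CC1=O)[C@H](CO[Si](c1ccccc1)(c1ccccc1)C(C)(C)C)[C@@H](c1ccc(O[Si](C(C)C)(C(C)C)C(C)C)c(OC)c1)O[C@@H]2[C@H](CO[Si](c1ccccc1)(c1ccccc1)C(C)(C)C)Oc1ccc(CCCO[Si](c2ccccc2)(c2ccccc2)C(C)(C)C)cc1OC | intermediate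
38 | fully silylated target (7-methoxy dienone; aryl TIPS and three TBDPS ethers) | COC1=C[C@]2(C=CC1=O)[C@H](CO[Si](c1ccccc1)(c1ccccc1)C(C)(C)C)[C@@H](c1ccc(O[Si](C(C)C)(C(C)C)C(C)C)c(OC)c1)O[C@@H]2[C@H](CO[Si](c1ccccc1)(c1ccccc1)C(C)(C)C)Oc1ccc(CCCO[Si](c2ccccc2)(c2ccccc2)C(C)(C)C)cc1OC | intermediate
39 | CNP0252711.1, (1S,3S,4R,5S)-3-(4-hydroxy-3-methoxyphenyl)-4-(hydroxymethyl)-1-[(1S)-2-hydroxy-1-[4-(3-hydroxypropyl)-2-methoxyphenoxy]ethyl]-7-methoxy-2-oxaspiro[4.5]deca-6,9-dien-8-one | COC1=C[C@]2(C=CC1=O)[C@H](CO)[C@@H](c1ccc(O)c(OC)c1)O[C@@H]2[C@H](CO)Oc1ccc(CCCO)cc1OC | target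

Total step count: 24. Longest linear sequence: 20 steps (1, 3–13, 17–24); step 2 and steps 14–16 are side branches.

Least certain steps

Step 8 (key step). The most likely failure is insufficient π-facial discrimination, because the C3 aryl group shields the face opposite the C4 group to some extent. A slow cycloaddition with thermal polymerisation of either partner is the second risk. Fallback: from 13, heating with the more reactive 1-methoxy-3-(trimethylsilyloxy)buta-1,3-diene at lower temperature should give the 10-methoxy cycloadduct F1. Its methoxy carbon bonds to C5, so dilute HCl in THF hydrolyses the enol ether and eliminates methanol across C9–C10. This comes back to the route at 16 and bypasses 15 and step 9.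

Step 17. Slow addition of the boron enolate to an aldehyde on a quaternary carbon could allow enolate decomposition, or a mismatched pairing could erode selectivity. Fallback: from 20, the smaller and more reactive lithium enolate of ethyl 2-(Ar'-oxy)acetate F2 (from 25 with EtI and K2CO3; LiN(iPr)2, THF, −78 °C) is added. The threo β-hydroxy ester F3 is separated from its diastereomers by chromatography and reduced with LiBH4, which comes back to the route at 30. Lithium enolates of aryloxyacetates tend to favour the erythro adduct, so this fallback trades selectivity for reactivity.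

Step 20. The C3 cation could lose the C4 proton and re-protonate, which would epimerise C4. Ionisation could also be too slow at an acidity the silyl ethers tolerate. Fallback: from 31, buffered HF·pyridine removes only the triethylsilyl group to give 32, which is isolated here. MsCl and Et3N at −20 °C then form the benzylic mesylate F4, which ionises and cyclises without protic acid to 33. PPTS in aqueous acetone then removes the ketal and comes back to the route at 34.

Step 13. Competing desilylation or oxidation at the secondary benzylic silyl ether, or sluggish reaction of the neopentyl ether, would lower chemoselectivity. Fallback: from 19, HF·pyridine/pyridine in THF at 0 °C cleaves the primary silyl ether selectively to alcohol F5. Dess–Martin periodinane then gives the aldehyde and comes back to the route at 20.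

Step 9. Protodesilylation of the enol ether faster than palladation would give the saturated ketone and erase the marker of the C10 arm. Fallback: from 15, PhSeCl at −78 °C selenenylates C9 regiospecifically to selenide F6. H2O2 with pyridine at 0 °C causes syn elimination of the selenoxide toward C10 and comes back to the route at 16.

Further compounds

F1 | step 8 | (3S,4R,5R)-3-Ar-10-methoxy-4-(TBDPS-oxymethyl)-8-(trimethylsilyloxy)-2-oxaspiro[4.5]dec-8-en-1-one (C10 epimers) | C1C[C@]2(C(OC)C=C1O[Si](C)(C)C)[C@H](CO[Si](c1ccccc1)(c1ccccc1)C(C)(C)C)[C@@H](c1ccc(O[Si](C(C)C)(C(C)C)C(C)C)c(OC)c1)OC2=O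
F2 | step 17 | ethyl 2-(Ar'-oxy)acetate | CCOC(=O)COc1ccc(CCCO[Si](c2ccccc2)(c2ccccc2)C(C)(C)C)cc1OC
F3 | step 17 | threo ethyl 2-(Ar'-oxy)-3-hydroxy ester from 20 (C1 and C1' as in 30) | CCOC(=O)[C@H](Oc1ccc(CCCO[Si](c2ccccc2)(c2ccccc2)C(C)(C)C)cc1OC)[C@@H](O)[C@@]1(C=CC2(CC1)OCCO2)[C@H](CO[Si](c1ccccc1)(c1ccccc1)C(C)(C)C)[C@H](O[Si](CC)(CC)CC)c1ccc(O[Si](C(C)C)(C(C)C)C(C)C)c(OC)c1
F4 | step 20 | C3 methanesulfonate of 32 | CC(C)(C)[Si](c1ccccc1)(c1ccccc1)OC[C@H](Oc1ccc(CCCO[Si](c2ccccc2)(c2ccccc2)C(C)(C)C)cc1OC)[C@@H](O)[C@@]1(C=CC2(CC1)OCCO2)[C@H](CO[Si](c1ccccc1)(c1ccccc1)C(C)(C)C)[C@H](OS(C)(=O)=O)c1ccc(O[Si](C(C)C)(C(C)C)C(C)C)c(OC)c1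
F5 | step 13 | C1 primary alcohol with C3 CH(OTES)Ar | OC[C@@]1(C=CC2(CC1)OCCO2)[C@H](CO[Si](c1ccccc1)(c1ccccc1)C(C)(C)C)[C@H](O[Si](CC)(CC)CC)c1ccc(O[Si](C(C)C)(C(C)C)C(C)C)c(OC)c1
F6 | step 9 | (3S,4R,5S)-3-Ar-9-(phenylselanyl)-4-(TBDPS-oxymethyl)-2-oxaspiro[4.5]decane-1,8-dione (C9 epimers) | O=C1CC[C@]2(CC1[Se]c1ccccc1)[C@H](CO[Si](c1ccccc1)(c1ccccc1)C(C)(C)C)[C@@H](c1ccc(O[Si](C(C)C)(C(C)C)C(C)C)c(OC)c1)OC2=O
A1 | alternative 1 | α-diazo ester with C4 diazo group and vanillyl-type ether on the C1 oxygen | COC(=O)C(=[N+]=[N-])[C@]1(C=CCCC1)[C@H](OCc1ccc(O[Si](C)(C)C(C)(C)C)c(OC)c1)[C@H](CO[Si](C)(C)C(C)(C)C)Oc1ccc(CCCO[Si](C)(C)C(C)(C)C)cc1OC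
A2 | alternative 1 | methyl 3-aryl-2-oxaspiro[4.5]dec-6-ene-4-carboxylate (C–H insertion product) | C1CC[C@]2(C=C1)[C@H](C(=O)OC)[C@@H](c1ccc(O[Si](C)(C)C(C)(C)C)c(OC)c1)O[C@@H]2[C@H](CO[Si](C)(C)C(C)(C)C)Oc1ccc(CCCO[Si](C)(C)C(C)(C)C)cc1OC
A3 | alternative 2 | trans-1-aryl-2-(silyloxymethyl)-5-methoxyspiro[2.5]octa-4,7-dien-6-one (spiro centre lost in the reaction) | COC1=CC2(C=CC1=O)[C@H](CO[Si](C)(C)C(C)(C)C)[C@H]2c1ccc(O[Si](C)(C)C(C)(C)C)c(OC)c1
A4 | alternative 2 | (S)-2-aryloxy-3-(tert-butyldimethylsilyloxy)propanal | O=C[C@H](CO[Si](C)(C)C(C)(C)C)Oc1ccc(CCCO[Si](C)(C)C(C)(C)C)cc1OC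
A5 | alternative 2 | fully tert-butyldimethylsilylated target | COC1=C[C@]2(C=CC1=O)[C@H](CO[Si](C)(C)C(C)(C)C)[C@@H](c1ccc(O[Si](C)(C)C(C)(C)C)c(OC)c1)O[C@@H]2[C@H](CO[Si](C)(C)C(C)(C)C)Oc1ccc(CCCO[Si](C)(C)C(C)(C)C)cc1OC
A6 | alternative 3 | 7-demethoxy symmetric dienone with free C4 hydroxymethyl group | O=C1C=CC2(C=C1)[C@H](CO)[C@@H](c1ccc(O[Si](C)(C)C(C)(C)C)c(OC)c1)O[C@@H]2[C@H](CO[Si](C)(C)C(C)(C)C)Oc1ccc(CCCO[Si](C)(C)C(C)(C)C)cc1OC
A7 | alternative 3 | tricyclic C6 ether with C7 hydroxyl | O=C1C=C[C@@]2([C@H](OC3)[C@H]1O)[C@H]3[C@@H](c1ccc(O[Si](C)(C)C(C)(C)C)c(OC)c1)O[C@@H]2[C@H](CO[Si](C)(C)C(C)(C)C)Oc1ccc(CCCO[Si](C)(C)C(C)(C)C)cc1OC
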